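## Retrosynthetic overview

1. Target ⇐ C15–O desilylation and C14 alcohol → aldehyde ⇐ ten-membered ring closed by ring-closing metathesis at C1=C10 on a preformed cis-fused α-methylene-γ-butyrolactone (germacrane numbering: lactone C6–O/C12=O, C7, C8–O-acyl, C14 on C10, C15 on C4, exo-methylene C11=C13).
2. Lactone ⇐ oxidative lactonisation of a C6-OH/C12-OH diol; the C6 alcohol (1,3-anti to O8) and the O8 3-methylbutanoate both come from one Evans–Tishchenko reduction of a β-hydroxy enone with 3-methylbutanal.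
3. Enone ⇐ C5–C6 union of an alkenyllithium (fragment 3: C1–C5, C15) with a Weinreb amide (C6–C14).
4. Weinreb amide ⇐ Evans syn-aldol at C7–C8 (sets 7S, 8R) of an N-acyloxazolidinone (fragment 1: C6, C7, C11–C13) with a β,γ-unsaturated aldehyde (fragment 2: C8–C10, C14).
5. Ring order: γ-lactone first (step 16), then the ten-membered carbocycle (step 17).

Assumption: the SMILES is taken as drawn, i.e. (6R,7S,8R) in germacrane numbering = (3aS,4R,6E,10E,11aR) in the ring-fusion name, with a cis-fused lactone and both ring alkenes cis within the ring; monomethyl itaconate 8 is the commercial 4-methyl ester.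

## Route

Steps 1–3 make fragment 1, steps 4–6 fragment 2, steps 7–10 fragment 3; steps 11–20 are the main line.

Step 1
Reactants: 1 3-chloro-2-(chloromethyl)prop-1-ene
Product: 2 1-({[2-(chloromethyl)prop-2-en-1-yl]oxy}methyl)-4-methoxybenzene
Conditions: 4-methoxybenzyl alcohol (1 equiv), NaH (1.1 equiv), THF/DMF, 0 °C; then 1 (3 equiv), 0 °C → rt
Reagents that add atoms: 4-methoxybenzyl alcohol, COc1ccc(CO)cc1
Why: Williamson ether synthesis (SN2 at an allylic chloride); the excess of the symmetrical dichloride 1 holds the reaction at mono-substitution.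

Step 2
Reactants: 2 1-({[2-(chloromethyl)prop-2-en-1-yl]oxy}methyl)-4-methoxybenzene
Product: 4 3-{[(4-methoxybenzyl)oxy]methyl}but-3-enoic acid, via Grignard reagent 3 (not isolated)
Conditions: Mg (3 equiv, I2-activated), THF, 0 °C, slow addition; CO2 (g), −40 °C → rt; 1 M HCl, 0 °C
Reagents that add atoms: carbon dioxide, O=C=O
Why: Grignard carboxylation; both termini of allyl reagent 3 are CH2, so either mode of attack gives the same β,γ-unsaturated acid, and the cold acidic work-up leaves the double bond unconjugated.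

Step 3
Reactants: 4 3-{[(4-methoxybenzyl)oxy]methyl}but-3-enoic acid; 5 (4S)-4-benzyl-1,3-oxazolidin-2-one
Product: 7 (4S)-4-benzyl-3-(3-{[(4-methoxybenzyl)oxy]methyl}but-3-enoyl)-1,3-oxazolidin-2-one, via mixed pivalic anhydride 6 (not isolated)
Conditions: PivCl, Et3N, THF, −20 °C; then 5, LiCl, −20 °C → rt
Reagents that add atoms: none
Why: N-acylation of the Evans auxiliary through a mixed anhydride; mild base at low temperature keeps the β,γ-double bond in place and the auxiliary stereocentre is untouched.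

Step 4
Reactants: 8 4-methoxy-2-methylidene-4-oxobutanoic acid (monomethyl itaconate)
Product: 10 methyl 3-(hydroxymethyl)but-3-enoate, via mixed carbonic anhydride 9 (not isolated)
Conditions: ClCO2Et, Et3N, THF, −10 °C; filter; NaBH4, THF/H2O, 0 °C; crude used at once
Reagents that add atoms: none
Why: chemoselective reduction of the free carboxylic acid through its mixed carbonic anhydride (NaBH4 attacks the activated acyl group and leaves the methyl ester alone).

Step 5
Reactants: 10 methyl 3-(hydroxymethyl)but-3-enoate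
Product: 11 methyl 3-{[(triethylsilyl)oxy]methyl}but-3-enoate
Conditions: TESCl, imidazole, CH2Cl2, 0 °C
Reagents that add atoms: chlorotriethylsilane, CC[Si](Cl)(CC)CC
Why: silylation of the primary allylic alcohol, done immediately so that the γ-hydroxy ester cannot lactonise.

Step 6
Reactants: 11 methyl 3-{[(triethylsilyl)oxy]methyl}but-3-enoate
Product: 12 3-{[(triethylsilyl)oxy]methyl}but-3-enal
Conditions: i-Bu2AlH (1.05 equiv), CH2Cl2, −78 °C; MeOH, aq. KNaC4H4O6; used at once as a cold solution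
Reagents that add atoms: none
Why: ester half-reduction with DIBAL-H at −78 °C; cold neutral work-up and immediate use avoid migration of the 1,1-disubstituted double bond into conjugation.

Step 7
Reactants: 13 prop-2-yn-1-ol
Product: 16 3-(trimethylsilyl)prop-2-yn-1-ol, via dilithio species 14 (not isolated), via bis-silyl ether 15 (not isolated)
Conditions: n-BuLi (2.1 equiv), THF, −78 °C; TMSCl (2.2 equiv), −78 °C → rt; 1 M HCl, rt
Reagents that add atoms: chlorotrimethylsilane, C[Si](C)(C)Cl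
Why: double deprotonation and C,O-bis-silylation, then selective hydrolysis of the labile O–Si bond.

Step 8
Reactants: 16 3-(trimethylsilyl)prop-2-yn-1-ol; 17 but-3-en-1-ylmagnesium bromide
Product: 19 (2E)-2-[(trimethylsilyl)methylidene]hex-5-en-1-ol, via magnesium chelate 18 (not isolated)
Conditions: 17 (3 equiv), CuI (10 mol%), THF/Et2O, 0 → 40 °C; aq. NH4Cl
Reagents that add atoms: none
Why: copper-catalysed anti-carbomagnesiation of a propargylic alkoxide (Duboudin type): the alkyl group adds to the carbon next to the carbinol, magnesium goes to the silicon-bearing carbon and is held cis to CH2O in the five-membered chelate 18, so after protonation silicon is cis to the butenyl chain (E).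

Step 9
Reactants: 19 (2E)-2-[(trimethylsilyl)methylidene]hex-5-en-1-ol
Product: 20 tert-butyl(dimethyl){[(2E)-2-[(trimethylsilyl)methylidene]hex-5-en-1-yl]oxy}silane
Conditions: TBSCl, imidazole, DMF, rt
Reagents that add atoms: tert-butyl(chloro)dimethylsilane, CC(C)(C)[Si](C)(C)Cl
Why: standard silylation of a primary alcohol; the alkene geometry is not touched.

Step 10
Reactants: 20 tert-butyl(dimethyl){[(2E)-2-[(trimethylsilyl)methylidene]hex-5-en-1-yl]oxy}silane
Product: 21 tert-butyl{[(2E)-2-(iodomethylidene)hex-5-en-1-yl]oxy}dimethylsilane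
Conditions: NIS (1.3 equiv), MeCN/ClCH2CN (4:1), 0 °C → rt, dark
Reagents that add atoms: N-iodosuccinimide, O=C1CCC(=O)N1I
Why: ipso-iododesilylation of a vinylsilane through a β-silyl cation, which proceeds with retention, so iodine ends cis to the butenyl chain and trans to CH2OTBS.

Step 11
Reactants: 7 (4S)-4-benzyl-3-(3-{[(4-methoxybenzyl)oxy]methyl}but-3-enoyl)-1,3-oxazolidin-2-one; 12 3-{[(triethylsilyl)oxy]methyl}but-3-enal
Product: 23 (4S)-4-benzyl-3-[(2S,3R)-3-hydroxy-2-{3-[(4-methoxybenzyl)oxy]prop-1-en-2-yl}-5-{[(triethylsilyl)oxy]methyl}hex-5-enoyl]-1,3-oxazolidin-2-one, via boron enolate 22 (not isolated)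
Conditions: Bu2BOTf (1.15 equiv), Et3N (1.3 equiv), CH2Cl2, −78 → 0 °C; 12 (1.3 equiv), −78 → −10 °C; pH 7 buffer, MeOH, 30% H2O2, 0 °C
Reagents that add atoms: none
Why: Evans syn-aldol reaction: the Z boron enolate 22 reacts at its α-carbon through a Zimmerman–Traxler chair on the face away from the benzyl group of the (S)-auxiliary, which sets C7 (S) and C8 (R) of the target in one step.

Step 12
Reactants: 23 (the aldol adduct of step 11)
Product: 24 (2S,3R)-3-hydroxy-N-methoxy-2-{3-[(4-methoxybenzyl)oxy]prop-1-en-2-yl}-N-methyl-5-{[(triethylsilyl)oxy]methyl}hex-5-enamide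
Conditions: MeNHOMe·HCl (3 equiv), AlMe3 (3 equiv), CH2Cl2, −20 → 0 °C; aq. KNaC4H4O6
Reagents that add atoms: N,O-dimethylhydroxylamine hydrochloride, CNOC.Cl
Why: aluminium-amide transamination of the imide to the Weinreb amide, assisted by the free β-hydroxyl; no stereocentre is touched and the auxiliary is recovered.

Step 13
Reactants: 24 (the Weinreb amide of step 12); 21 tert-butyl{[(2E)-2-(iodomethylidene)hex-5-en-1-yl]oxy}dimethylsilane
Product: 26 (5E,8S,9R)-5-({[tert-butyl(dimethyl)silyl]oxy}methyl)-9-hydroxy-8-{3-[(4-methoxybenzyl)oxy]prop-1-en-2-yl}-11-{[(triethylsilyl)oxy]methyl}dodeca-1,5,11-trien-7-one, via alkenyllithium 25 (not isolated)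
Conditions: 21 (1.6 equiv), t-BuLi (3.2 equiv), Et2O, −78 °C; added to 24 pre-treated with i-PrMgCl (1.05 equiv), THF, −78 → −40 °C; aq. NH4Cl
Reagents that add atoms: none
Why: Weinreb ketone synthesis: iodine–lithium exchange retains the alkene geometry and the N-methoxy-N-methylamide stops the addition at the ketone; no stereocentre is touched.

Step 14
Reactants: 26 (the β-hydroxy enone of step 13); 27 3-methylbutanal
Product: 29 (5E,7R,8R,9R)-5-({[tert-butyl(dimethyl)silyl]oxy}methyl)-7-hydroxy-8-{3-[(4-methoxybenzyl)oxy]prop-1-en-2-yl}-11-{[(triethylsilyl)oxy]methyl}dodeca-1,5,11-trien-9-yl 3-methylbutanoate, via hemiacetal 28 (not isolated)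
Conditions: 27 (6 equiv), SmI2 (0.3 equiv), THF, −10 °C, dark
Reagents that add atoms: none
Why: Evans–Tishchenko reduction: hydride is delivered intramolecularly from hemiacetal 28 within a samarium-bound chair, which gives the 1,3-anti C6 alcohol (6R of the target) and at the same time places the 3-methylbutanoyl group on O8.

Step 15
Reactants: 29 (the hydroxy ester of step 14)
Product: 30 (5E,7R,8R,9R)-5-({[tert-butyl(dimethyl)silyl]oxy}methyl)-7-hydroxy-8-(3-hydroxyprop-1-en-2-yl)-11-{[(triethylsilyl)oxy]methyl}dodeca-1,5,11-trien-9-yl 3-methylbutanoate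
Conditions: DDQ (1.3 equiv), CH2Cl2/pH 7 buffer (10:1), 0 °C
Reagents that add atoms: none
Why: oxidative cleavage of the electron-rich 4-methoxybenzyl ether; the silyl ethers, the ester and the alkenes are untouched under buffered conditions.

Step 16
Reactants: 30 (the diol of step 15)
Product: 33 (1R)-1-[(2R,3S)-2-[(1E)-2-({[tert-butyl(dimethyl)silyl]oxy}methyl)hexa-1,5-dien-1-yl]-4-methylidene-5-oxooxolan-3-yl]-3-{[(triethylsilyl)oxy]methyl}but-3-en-1-yl 3-methylbutanoate, via hydroxy enal 31 (not isolated), via lactol 32 (not isolated)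
Conditions: TEMPO (0.2 equiv), PhI(OAc)2 (2.5 equiv), CH2Cl2, rt
Reagents that add atoms: none
Why: TEMPO/PhI(OAc)2 oxidative lactonisation: the primary allylic alcohol is oxidised in preference to the secondary one, the aldehyde 31 is trapped by the C6 hydroxyl as lactol 32 and oxidised again; the cis ring fusion follows from C6 and C7 set in steps 14 and 11.

Step 17
Reactants: 33 (the α-methylene lactone of step 16)
Product: 34 (3aS,4R,6E,10E,11aR)-10-({[tert-butyl(dimethyl)silyl]oxy}methyl)-3-methylidene-2-oxo-6-{[(triethylsilyl)oxy]methyl}-2,3,3a,4,5,8,9,11a-octahydrocyclodeca[b]furan-4-yl 3-methylbutanoate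
Conditions: second-generation Grubbs catalyst (H2IMes)(PCy3)Cl2Ru=CHPh (15 mol%, two portions), 1,4-benzoquinone (20 mol%), toluene (1 mM), 80 °C
Reagents that add atoms: none
Why: ring-closing metathesis: ruthenium loads on the terminal vinyl group and closes onto the 1,1-disubstituted alkene; the cis-fused lactone holds both chains on one face, the conjugated exo-methylene and the trisubstituted alkene stay out of the reaction, and the ten-membered ring strongly favours the ring-cis (6E) trisubstituted alkene next to the existing cis alkene.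

Step 18
Reactants: 34 (the macrocycle of step 17)
Product: 35 (3aS,4R,6E,10E,11aR)-10-({[tert-butyl(dimethyl)silyl]oxy}methyl)-6-(hydroxymethyl)-3-methylidene-2-oxo-2,3,3a,4,5,8,9,11a-octahydrocyclodeca[b]furan-4-yl 3-methylbutanoate
Conditions: PPTS (0.2 equiv), MeOH/CH2Cl2 (1:1), 0 °C
Reagents that add atoms: none
Why: acid-catalysed methanolysis: the primary triethylsilyl ether is far more labile than the tert-butyldimethylsilyl ether, and the lactone and ester are stable.

Step 19
Reactants: 35 (the C14 alcohol of step 18)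
Product: 36 (3aS,4R,6E,10E,11aR)-10-({[tert-butyl(dimethyl)silyl]oxy}methyl)-6-formyl-3-methylidene-2-oxo-2,3,3a,4,5,8,9,11a-octahydrocyclodeca[b]furan-4-yl 3-methylbutanoate
Conditions: MnO2 (20 equiv), CH2Cl2, rt
Reagents that add atoms: none
Why: MnO2 oxidation of the only free alcohol, a primary allylic one, to the enal without touching the alkene geometry.

Step 20
Reactants: 36 (the enal of step 19)
Product: 37 (3aS,4R,6E,10E,11aR)-6-formyl-10-(hydroxymethyl)-3-methylidene-2-oxo-2,3,3a,4,5,8,9,11a-octahydrocyclodeca[b]furan-4-yl 3-methylbutanoate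
Conditions: HF·pyridine, pyridine, THF, 0 °C → rt
Reagents that add atoms: none
Why: fluoride-mediated cleavage of the silyl ether under buffered, mildly acidic conditions that the enal, the α-methylene lactone and the ester tolerate.

## Compound list

1 | 3-chloro-2-(chloromethyl)prop-1-ene | ClCC(=C)CCl | starting material
2 | 1-({[2-(chloromethyl)prop-2-en-1-yl]oxy}methyl)-4-methoxybenzene | C=C(CCl)COCc1ccc(OC)cc1 | intermediate
3 | [2-({[(4-methoxyphenyl)methyl]oxy}methyl)prop-2-en-1-yl]magnesium chloride | C=C(C[Mg]Cl)COCc1ccc(OC)cc1 | intermediate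
4 | 3-{[(4-methoxybenzyl)oxy]methyl}but-3-enoic acid | C=C(CC(=O)O)COCc1ccc(OC)cc1 | intermediate
5 | (4S)-4-benzyl-1,3-oxazolidin-2-one | O=C1OC[C@H](Cc2ccccc2)N1 | starting material
6 | 3-{[(4-methoxybenzyl)oxy]methyl}but-3-enoic 2,2-dimethylpropanoic anhydride | C=C(CC(=O)OC(=O)C(C)(C)C)COCc1ccc(OC)cc1 | intermediate
7 | (4S)-4-benzyl-3-(3-{[(4-methoxybenzyl)oxy]methyl}but-3-enoyl)-1,3-oxazolidin-2-one | C=C(COCc1ccc(OC)cc1)CC(=O)N2C(=O)OC[C@@H]2Cc3ccccc3 | intermediate
8 | 4-methoxy-2-methylidene-4-oxobutanoic acid (monomethyl itaconate) | C=C(CC(=O)OC)C(=O)O | starting material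
9 | ethoxycarbonyl 4-methoxy-2-methylidene-4-oxobutanoate (mixed carbonic anhydride) | C=C(CC(=O)OC)C(=O)OC(=O)OCC | intermediate
10 | methyl 3-(hydroxymethyl)but-3-enoate | C=C(CO)CC(=O)OC | intermediate
11 | methyl 3-{[(triethylsilyl)oxy]methyl}but-3-enoate | C=C(CO[Si](CC)(CC)CC)CC(=O)OC | intermediate
12 | 3-{[(triethylsilyl)oxy]methyl}but-3-enal | C=C(CO[Si](CC)(CC)CC)CC=O | intermediate
13 | prop-2-yn-1-ol | C#CCO | starting material
14 | lithium 3-lithioprop-2-yn-1-olate | [Li]C#CCO[Li] | intermediate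
15 | trimethyl{3-[(trimethylsilyl)oxy]prop-1-yn-1-yl}silane | C[Si](C)(C)C#CCO[Si](C)(C)C | intermediate
16 | 3-(trimethylsilyl)prop-2-yn-1-ol | C[Si](C)(C)C#CCO | intermediate
17 | but-3-en-1-ylmagnesium bromide | C=CCC[Mg]Br | starting material
18 | 4-(but-3-en-1-yl)-3-(trimethylsilyl)-2,5-dihydro-1,2-oxamagnesole (cyclic alkenylmagnesium alkoxide) | C[Si](C)(C)C1=C(CCC=C)CO[Mg]1 | intermediate
19 | (2E)-2-[(trimethylsilyl)methylidene]hex-5-en-1-ol | C[Si](C)(C)/C=C(/CO)CCC=C | intermediate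
20 | tert-butyl(dimethyl){[(2E)-2-[(trimethylsilyl)methylidene]hex-5-en-1-yl]oxy}silane | C[Si](C)(C)/C=C(/CO[Si](C)(C)C(C)(C)C)CCC=C | intermediate
21 | tert-butyl{[(2E)-2-(iodomethylidene)hex-5-en-1-yl]oxy}dimethylsilane | I/C=C(/CO[Si](C)(C)C(C)(C)C)CCC=C | intermediate
22 | (4S)-4-benzyl-3-[(1Z)-1-[(dibutylboranyl)oxy]-3-{[(4-methoxybenzyl)oxy]methyl}buta-1,3-dien-1-yl]-1,3-oxazolidin-2-one | CCCCB(CCCC)O/C(=C\C(=C)COCc1ccc(OC)cc1)N2C(=O)OC[C@@H]2Cc3ccccc3 | intermediate
23 | (4S)-4-benzyl-3-[(2S,3R)-3-hydroxy-2-{3-[(4-methoxybenzyl)oxy]prop-1-en-2-yl}-5-{[(triethylsilyl)oxy]methyl}hex-5-enoyl]-1,3-oxazolidin-2-one | C=C(CO[Si](CC)(CC)CC)C[C@@H](O)[C@H](C(=C)COCc1ccc(OC)cc1)C(=O)N2C(=O)OC[C@@H]2Cc3ccccc3 | intermediate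
24 | (2S,3R)-3-hydroxy-N-methoxy-2-{3-[(4-methoxybenzyl)oxy]prop-1-en-2-yl}-N-methyl-5-{[(triethylsilyl)oxy]methyl}hex-5-enamide | C=C(CO[Si](CC)(CC)CC)C[C@@H](O)[C@H](C(=C)COCc1ccc(OC)cc1)C(=O)N(C)OC | intermediate
25 | [(1E)-2-({[tert-butyl(dimethyl)silyl]oxy}methyl)hexa-1,5-dien-1-yl]lithium | [Li]/C=C(/CO[Si](C)(C)C(C)(C)C)CCC=C | intermediate
26 | (5E,8S,9R)-5-({[tert-butyl(dimethyl)silyl]oxy}methyl)-9-hydroxy-8-{3-[(4-methoxybenzyl)oxy]prop-1-en-2-yl}-11-{[(triethylsilyl)oxy]methyl}dodeca-1,5,11-trien-7-one | C=C(CO[Si](CC)(CC)CC)C[C@@H](O)[C@H](C(=C)COCc1ccc(OC)cc1)C(=O)/C=C(/CO[Si](C)(C)C(C)(C)C)CCC=C | intermediate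
27 | 3-methylbutanal | CC(C)CC=O | starting material
28 | (5E,8S,9R)-5-({[tert-butyl(dimethyl)silyl]oxy}methyl)-9-[(1-hydroxy-3-methylbutyl)oxy]-8-{3-[(4-methoxybenzyl)oxy]prop-1-en-2-yl}-11-{[(triethylsilyl)oxy]methyl}dodeca-1,5,11-trien-7-one (samarium-bound hemiacetal, drawn free) | C=C(CO[Si](CC)(CC)CC)C[C@@H](OC(O)CC(C)C)[C@H](C(=C)COCc1ccc(OC)cc1)C(=O)/C=C(/CO[Si](C)(C)C(C)(C)C)CCC=C | intermediate
29 | (5E,7R,8R,9R)-5-({[tert-butyl(dimethyl)silyl]oxy}methyl)-7-hydroxy-8-{3-[(4-methoxybenzyl)oxy]prop-1-en-2-yl}-11-{[(triethylsilyl)oxy]methyl}dodeca-1,5,11-trien-9-yl 3-methylbutanoate | C=C(CO[Si](CC)(CC)CC)C[C@@H](OC(=O)CC(C)C)[C@H](C(=C)COCc1ccc(OC)cc1)[C@H](O)/C=C(/CO[Si](C)(C)C(C)(C)C)CCC=C | intermediate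
30 | (5E,7R,8R,9R)-5-({[tert-butyl(dimethyl)silyl]oxy}methyl)-7-hydroxy-8-(3-hydroxyprop-1-en-2-yl)-11-{[(triethylsilyl)oxy]methyl}dodeca-1,5,11-trien-9-yl 3-methylbutanoate | C=C(CO[Si](CC)(CC)CC)C[C@@H](OC(=O)CC(C)C)[C@H](C(=C)CO)[C@H](O)/C=C(/CO[Si](C)(C)C(C)(C)C)CCC=C | intermediate
31 | (5E,7R,8R,9R)-5-({[tert-butyl(dimethyl)silyl]oxy}methyl)-7-hydroxy-8-(3-oxoprop-1-en-2-yl)-11-{[(triethylsilyl)oxy]methyl}dodeca-1,5,11-trien-9-yl 3-methylbutanoate | C=C(CO[Si](CC)(CC)CC)C[C@@H](OC(=O)CC(C)C)[C@H](C(=C)C=O)[C@H](O)/C=C(/CO[Si](C)(C)C(C)(C)C)CCC=C | intermediate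
32 | (1R)-1-[(2R,3S)-2-[(1E)-2-({[tert-butyl(dimethyl)silyl]oxy}methyl)hexa-1,5-dien-1-yl]-5-hydroxy-4-methylideneoxolan-3-yl]-3-{[(triethylsilyl)oxy]methyl}but-3-en-1-yl 3-methylbutanoate (both lactol epimers) | C=C1C(O)O[C@H](/C=C(/CO[Si](C)(C)C(C)(C)C)CCC=C)[C@@H]1[C@@H](CC(=C)CO[Si](CC)(CC)CC)OC(=O)CC(C)C | intermediate
33 | (1R)-1-[(2R,3S)-2-[(1E)-2-({[tert-butyl(dimethyl)silyl]oxy}methyl)hexa-1,5-dien-1-yl]-4-methylidene-5-oxooxolan-3-yl]-3-{[(triethylsilyl)oxy]methyl}but-3-en-1-yl 3-methylbutanoate | C=C1C(=O)O[C@H](/C=C(/CO[Si](C)(C)C(C)(C)C)CCC=C)[C@@H]1[C@@H](CC(=C)CO[Si](CC)(CC)CC)OC(=O)CC(C)C | intermediate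
34 | (3aS,4R,6E,10E,11aR)-10-({[tert-butyl(dimethyl)silyl]oxy}methyl)-3-methylidene-2-oxo-6-{[(triethylsilyl)oxy]methyl}-2,3,3a,4,5,8,9,11a-octahydrocyclodeca[b]furan-4-yl 3-methylbutanoate | C=C1C(=O)O[C@@H]2/C=C(/CO[Si](C)(C)C(C)(C)C)CC/C=C(/CO[Si](CC)(CC)CC)C[C@@H](OC(=O)CC(C)C)[C@H]12 | intermediate
35 | (3aS,4R,6E,10E,11aR)-10-({[tert-butyl(dimethyl)silyl]oxy}methyl)-6-(hydroxymethyl)-3-methylidene-2-oxo-2,3,3a,4,5,8,9,11a-octahydrocyclodeca[b]furan-4-yl 3-methylbutanoate | C=C1C(=O)O[C@@H]2/C=C(/CO[Si](C)(C)C(C)(C)C)CC/C=C(/CO)C[C@@H](OC(=O)CC(C)C)[C@H]12 | intermediate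
36 | (3aS,4R,6E,10E,11aR)-10-({[tert-butyl(dimethyl)silyl]oxy}methyl)-6-formyl-3-methylidene-2-oxo-2,3,3a,4,5,8,9,11a-octahydrocyclodeca[b]furan-4-yl 3-methylbutanoate | C=C1C(=O)O[C@@H]2/C=C(/CO[Si](C)(C)C(C)(C)C)CC/C=C(/C=O)C[C@@H](OC(=O)CC(C)C)[C@H]12 | intermediate
37 | (3aS,4R,6E,10E,11aR)-6-formyl-10-(hydroxymethyl)-3-methylidene-2-oxo-2,3,3a,4,5,8,9,11a-octahydrocyclodeca[b]furan-4-yl 3-methylbutanoate | C=C1C(=O)O[C@@H]2/C=C(/CO)CC/C=C(/C=O)C[C@@H](OC(=O)CC(C)C)[C@H]12 | target

## Step count, longest linear sequence and the three weakest steps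

Total step count: 20.
Longest linear sequence: 13 steps (steps 1–3, then 11–20; the path through steps 4–6 is equally long). The alkenyl iodide branch (steps 7–10) joins at step 13.

Step 8 (anti-carbomagnesiation of the silylated propargylic alcohol). Addition of a primary alkyl Grignard reagent to the hindered silyl alkyne may be slow or give regioisomers. In the fallback the alkene geometry is built by syn-carbocupration instead. Compound 13 is silylated (TBSCl, imidazole, DMF) to tert-butyl(dimethyl)(prop-2-yn-1-yloxy)silane F1. Grignard reagent 17 and CuBr·SMe2 (Et2O/Me2S, −45 °C) give but-3-en-1-ylcopper F2, which adds syn across the alkyne of F1 at −25 °C, the butenyl group going to the internal carbon and copper to the terminal one, to give [(1E)-2-({[tert-butyl(dimethyl)silyl]oxy}methyl)hexa-1,5-dien-1-yl]copper F3. Iodine (−60 → 0 °C) then replaces copper with retention and gives 21 directly. This fallback sets out from 13 (with 17) and comes back to the route at 21, replacing steps 7–10.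

Step 13 (alkenyllithium addition to the hydroxy Weinreb amide). The hindered alkenyllithium may enolise the amide, and the product 26 is a base-sensitive β-hydroxy ketone with an acidic α-hydrogen, so retro-aldol cleavage or epimerisation at C7 is possible. The fallback makes the ketone under neutral conditions by a palladium-catalysed thioester–organozinc (Fukuyama) coupling. Aldol adduct 23 is treated with EtSH/n-BuLi (THF, 0 °C) to give S-ethyl (2S,3R)-3-hydroxy-2-{3-[(4-methoxybenzyl)oxy]prop-1-en-2-yl}-5-{[(triethylsilyl)oxy]methyl}hex-5-enethioate F4, with recovery of auxiliary 5. Alkenyllithium 25, made from 21 as in step 13, is transmetallated with ZnBr2 to bromo[(1E)-2-({[tert-butyl(dimethyl)silyl]oxy}methyl)hexa-1,5-dien-1-yl]zinc F5. F4 and F5 (2.5 equiv) are coupled with PdCl2(PPh3)2 (5 mol%) in THF/toluene at rt to give 26. This fallback sets out from 23 and 21 and comes back at 26, replacing steps 12 and 13.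

Step 17 (ring-closing metathesis to the ten-membered ring). This is the least certain step: a medium ring is formed, the new alkene is trisubstituted and the 1,1-disubstituted partner is flanked by a bulky silyl ether, so oligomerisation or no turnover is possible. In the fallback the order of steps 17 and 18 is reversed, so that the ring is closed on a free allylic alcohol. PPTS/MeOH (0 °C) converts 33 into (1R)-1-[(2R,3S)-2-[(1E)-2-({[tert-butyl(dimethyl)silyl]oxy}methyl)hexa-1,5-dien-1-yl]-4-methylidene-5-oxooxolan-3-yl]-3-(hydroxymethyl)but-3-en-1-yl 3-methylbutanoate F6. Its unhindered allylic hydroxyl next to the 1,1-disubstituted alkene assists the metathesis (hydroxyl-assisted ring closure with the same ruthenium catalyst, toluene, 1 mM, 80 °C) and gives 35 directly. This fallback sets out from 33 and comes back at 35.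

## Further compounds

F1 | step 8 | tert-butyl(dimethyl)(prop-2-yn-1-yloxy)silane | C#CCO[Si](C)(C)C(C)(C)C
F2 | step 8 | but-3-en-1-ylcopper | C=CCC[Cu]
F3 | step 8 | [(1E)-2-({[tert-butyl(dimethyl)silyl]oxy}methyl)hexa-1,5-dien-1-yl]copper | [Cu]/C=C(/CO[Si](C)(C)C(C)(C)C)CCC=C
F4 | step 13 | S-ethyl (2S,3R)-3-hydroxy-2-{3-[(4-methoxybenzyl)oxy]prop-1-en-2-yl}-5-{[(triethylsilyl)oxy]methyl}hex-5-enethioate | C=C(CO[Si](CC)(CC)CC)C[C@@H](O)[C@H](C(=C)COCc1ccc(OC)cc1)C(=O)SCC
F5 | step 13 | bromo[(1E)-2-({[tert-butyl(dimethyl)silyl]oxy}methyl)hexa-1,5-dien-1-yl]zinc | Br[Zn]/C=C(/CO[Si](C)(C)C(C)(C)C)CCC=C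
F6 | step 17 | (1R)-1-[(2R,3S)-2-[(1E)-2-({[tert-butyl(dimethyl)silyl]oxy}methyl)hexa-1,5-dien-1-yl]-4-methylidene-5-oxooxolan-3-yl]-3-(hydroxymethyl)but-3-en-1-yl 3-methylbutanoate | C=C1C(=O)O[C@H](/C=C(/CO[Si](C)(C)C(C)(C)C)CCC=C)[C@@H]1[C@@H](CC(=C)CO)OC(=O)CC(C)C
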